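The hydroazulene is disconnected at the ring-fusion bond C6–C10 and the olefinic bond C3–C4. This opens both rings at once: the seven-membered ring splits into a three-carbon unit (C4–C6, an allene) and a four-carbon unit (C10, C1–C3, a 2-silyloxydiene), while the cyclopentane carbons C7–C9 become the tether between them. A gold-catalysed intramolecular (4+3) cycloaddition of this acyclic allene–diene closes the five- and seven-membered rings in one operation and sets the quaternary C6 and C10 under control of the C9 carbinol. The cycloadduct's enol ether is the C1 ketone; one alkene migration places C3=C4, and the C9 hydroxyl finally directs reduction at C1 and C7.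

Key step: step 6

Numbering used here (not IUPAC): the ten ring carbons are counted round the periphery. C1 = CH–O of the seven-membered ring next to the ring-fusion CH, C2 = CH2, C3 = C(CH3)=, C4 = =CH, C5 = CH2, C6 = ring-fusion C(CH3), C7 = CH–O of the five-membered ring, C8 = CH2, C9 = C(OH)(i-Pr), C10 = ring-fusion CH. β is the face of the C6 methyl group.

Remark on the chemistry: the C7 carbinol is formed in step 3 with the configuration expected for chelation control (epimeric to the target). It is carried in that form and corrected by oxidation and hydroxyl-directed reduction in steps 9 and 10.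

Step 1
Reactants: 1 4-methyl-3-oxopentanenitrile
Product: 2 (3S)-3-hydroxy-3-(propan-2-yl)hex-5-enenitrile
Conditions: enantiopure B-allyl-10-phenyl-9-borabicyclo[3.3.2]decane (antipode that allylates the Re face), Et2O, −78 °C; then aq. NH4Cl
Reagents that add atoms: B-allyl-10-phenyl-9-borabicyclo[3.3.2]decane, C=CCB1C2CCCC(CCC2)C1c3ccccc3
Why: Reagent-controlled asymmetric allylboration of a ketone through a six-membered chair transition state, in which the chiral borabicycle should distinguish the large isopropyl from the small cyanomethyl group and so set the C9 tertiary carbinol by Re-face attack.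

Step 2
Reactants: 2 (3S)-3-hydroxy-3-(propan-2-yl)hex-5-enenitrile
Product: 4 (3R)-3-hydroxy-5-oxo-3-(propan-2-yl)pentanenitrile, via ozonide 3 (not isolated)
Conditions: O3, CH2Cl2, −78 °C; then PPh3, −78 °C to rt
Reagents that add atoms: ozone, [O-][O+]=O
Why: Ozonolysis with reductive work-up cleaves only the terminal alkene (nitrile and tertiary alcohol are inert) and leaves the C9 stereocentre untouched.

Step 3
Reactants: 4 (3R)-3-hydroxy-5-oxo-3-(propan-2-yl)pentanenitrile; 5 1-bromobut-2-yne
Product: 6 (3R,5R)-3,5-dihydroxy-6-methyl-3-(propan-2-yl)octa-6,7-dienenitrile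
Conditions: In powder, THF/H2O (1:1), rt
Reagents that add atoms: none
Why: Barbier-type indium-mediated coupling in water, in which the γ-substituted propargyl bromide should react at its methyl-bearing carbon to give the α-allenyl carbinol chemoselectively at the aldehyde; chelation of indium by the free C9 hydroxyl is expected to favour the 5R epimer shown, whose C7 centre is corrected later.

Step 4
Reactants: 6 (3R,5R)-3,5-dihydroxy-6-methyl-3-(propan-2-yl)octa-6,7-dienenitrile
Product: 8 (2E,6S,8R)-6,8-dihydroxy-9-methyl-6-(propan-2-yl)undeca-2,9,10-trien-4-one, via ketimine 7 (not isolated)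
Conditions: (E)-MeCH=CHMgBr (5 equiv), THF, 0 °C to rt; then sat. aq. NH4Cl, rt
Reagents that add atoms: (E)-prop-1-en-1-ylmagnesium bromide, C/C=C/[Mg]Br; water, O
Why: Grignard addition to a nitrile stops at the N-magnesio ketimine (the β-alkoxide assists addition and suppresses α-deprotonation and elimination), and mild aqueous hydrolysis should give the (E)-enone without touching the allene or the stereocentres.

Step 5
Reactants: 8 (2E,6S,8R)-6,8-dihydroxy-9-methyl-6-(propan-2-yl)undeca-2,9,10-trien-4-one
Product: 9 triethyl{[(2E,4Z,6R,8R)-9-methyl-6-(propan-2-yl)-6,8-bis(triethylsilyloxy)undeca-2,4,9,10-tetraen-4-yl]oxy}silane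
Conditions: Et3SiOTf (4 equiv), Et3N (6 equiv), CH2Cl2, −78 to 0 °C
Reagents that add atoms: triethylsilyl trifluoromethanesulfonate, CC[Si](CC)(CC)OS(=O)(=O)C(F)(F)F
Why: Silyl triflate with amine silylates both hydroxyls and soft-enolises the enone at the α'-methylene (C10) to the 2-silyloxydiene, the Z enol ether being favoured by allylic strain against the quaternary C9.

Step 6
Reactants: 9 triethyl{[(2E,4Z,6R,8R)-9-methyl-6-(propan-2-yl)-6,8-bis(triethylsilyloxy)undeca-2,4,9,10-tetraen-4-yl]oxy}silane
Product: 10 triethyl({(1R,3R,3aS,6R,8aR)-6,8a-dimethyl-3-(propan-2-yl)-1,3-bis[(triethylsilyl)oxy]-1,2,3,3a,6,8a-hexahydroazulen-4-yl}oxy)silane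
Conditions: [Au{P(t-Bu)2(biphenyl-2-yl)}(NCMe)]SbF6 (5 mol%), 4 Å molecular sieves, CH2Cl2, −20 °C to rt
Reagents that add atoms: none
Why: The cationic gold complex activates the allene as a gold-bound allyl cation (C4–C5–C6), which adds across the termini of the 2-silyloxydiene (nucleophilic C10 to the more substituted terminus C6, C3 to C4), and the resulting gold carbene at C5 collapses by 1,2-hydride shift from C4 (C6 bears no hydrogen) to release the catalyst and the C4=C5 bond. The closest known reaction is the gold- or platinum-catalysed intramolecular (4C+3C) cycloaddition of allene-tethered 1,3-dienes to trans-fused bicyclo[5.3.0]decadienes. The five-membered ring closes through the C6–C10 bond (5-exo attack on the tethered allene carbon, tether C7–C9) and the seven-membered ring through the C3–C4 bond as the (4+3) ring. C10 is controlled by C9, because allylic strain in the Z enol ether holds the C9–O bond in the diene plane so that the tether delivers C6 to the face opposite isopropyl; C6 is set by the extended cycloaddition geometry typical of this reaction, which gives the trans ring fusion with the C6 methyl cis to C1; the C3 centre (methyl β) is transient and is erased in step 7. The step needs (4+3) selectivity over ring contraction by 1,2-alkyl shift ((4+2) products) and over O-cyclisation or ionisation of the allylic silyl ether; the electron-rich biarylphosphine ligand, full silyl protection and low temperature are chosen for this.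

Step 7
Reactants: 10 triethyl({(1R,3R,3aS,6R,8aR)-6,8a-dimethyl-3-(propan-2-yl)-1,3-bis[(triethylsilyl)oxy]-1,2,3,3a,6,8a-hexahydroazulen-4-yl}oxy)silane
Product: 11 triethyl({(1R,3R,3aS,8aR)-6,8a-dimethyl-3-(propan-2-yl)-1,3-bis[(triethylsilyl)oxy]-1,2,3,3a,8,8a-hexahydroazulen-4-yl}oxy)silane
Conditions: RuHCl(CO)(PPh3)3 (5 mol%), toluene, 80 °C
Reagents that add atoms: none
Why: Ruthenium hydride-catalysed positional isomerisation (hydrometallation and β-hydride elimination) of a skipped diene, in which the C4=C5 bond can migrate only towards C3 (C6 is quaternary) and should stop at the conjugated, trisubstituted silyl dienol ether as the thermodynamic sink; no stereocentre is formed.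

Step 8
Reactants: 11 triethyl({(1R,3R,3aS,8aR)-6,8a-dimethyl-3-(propan-2-yl)-1,3-bis[(triethylsilyl)oxy]-1,2,3,3a,8,8a-hexahydroazulen-4-yl}oxy)silane
Product: 12 (1R,3R,3aR,8aR)-1,3-dihydroxy-6,8a-dimethyl-3-(propan-2-yl)-1,2,3,3a,8,8a-hexahydroazulen-4(5H)-one
Conditions: TBAF, AcOH (1:1), THF, −78 °C to rt
Reagents that add atoms: none
Why: Fluoride cleaves the silyl dienol ether to the dienolate, whose kinetic protonation at the α-carbon C2 by the acetic acid buffer should give the β,γ-unsaturated ketone (deconjugative protonation), while the same reagent removes both silyl ethers; buffering guards against reconjugation, epimerisation at C10 and retro-aldol cleavage.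

Step 9
Reactants: 12 (1R,3R,3aR,8aR)-1,3-dihydroxy-6,8a-dimethyl-3-(propan-2-yl)-1,2,3,3a,8,8a-hexahydroazulen-4(5H)-one
Product: 13 (3R,3aR,8aR)-3-hydroxy-6,8a-dimethyl-3-(propan-2-yl)-2,3,3a,5,8,8a-hexahydroazulene-1,4-dione
Conditions: Dess–Martin periodinane, NaHCO3, CH2Cl2, 0 °C to rt
Reagents that add atoms: none
Why: Dess–Martin oxidation of the only secondary hydroxyl (the tertiary C9 hydroxyl cannot be oxidised) under buffered conditions erases the mis-set C7 stereocentre without moving the β,γ-double bond.

Step 10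
Reactants: 13 (3R,3aR,8aR)-3-hydroxy-6,8a-dimethyl-3-(propan-2-yl)-2,3,3a,5,8,8a-hexahydroazulene-1,4-dione
Product: 14 (1S,3R,3aS,4S,8aR)-6,8a-dimethyl-3-(propan-2-yl)-1,2,3,3a,4,5,8,8a-octahydroazulene-1,3,4-triol
Conditions: Me4NBH(OAc)3 (excess), MeCN/AcOH (1:1), −30 to −20 °C
Reagents that add atoms: none
Why: Evans–Saksena reduction, in which the C9 hydroxyl binds the triacetoxyborohydride and delivers hydride intramolecularly to both β-carbonyls from its own (β) face, so that the new hydroxyls at C1 and C7 should both emerge anti (α) to the C9 hydroxyl.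

Step 11
Reactants: 14 (1S,3R,3aS,4S,8aR)-6,8a-dimethyl-3-(propan-2-yl)-1,2,3,3a,4,5,8,8a-octahydroazulene-1,3,4-triol; 15 angelic acid ((2Z)-2-methylbut-2-enoic acid), of which two equivalents are consumed
Product: 16 (1S,3R,3aS,4S,8aR)-3-hydroxy-6,8a-dimethyl-3-(propan-2-yl)-1,2,3,3a,4,5,8,8a-octahydroazulene-1,4-diyl bis[(2Z)-2-methylbut-2-enoate]
Conditions: 15 (2.5 equiv), 2,4,6-trichlorobenzoyl chloride (2.5 equiv), Et3N, toluene, rt; then 14, 80 °C
Reagents that add atoms: angelic acid (the second equivalent of 15, which supplies the second angeloyl group), C/C=C(/C)C(=O)O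
Why: Yamaguchi-type acylation through the angelic 2,4,6-trichlorobenzoic mixed anhydride should acylate the two secondary hydroxyls, one angeloyl group each (the tertiary C9 hydroxyl is too hindered), under conditions chosen to preserve the Z geometry of the angeloyl group; no stereocentre is affected.

Compound list
1 | 4-methyl-3-oxopentanenitrile | CC(C)C(=O)CC#N | starting material
2 | (3S)-3-hydroxy-3-(propan-2-yl)hex-5-enenitrile | C=CC[C@@](O)(C(C)C)CC#N | intermediate
3 | ozonide of 2: (3R)-3-hydroxy-3-(propan-2-yl)-4-(1,2,4-trioxolan-3-yl)butanenitrile (formed in the flask) | C1OC(C[C@@](O)(C(C)C)CC#N)OO1 | intermediate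
4 | (3R)-3-hydroxy-5-oxo-3-(propan-2-yl)pentanenitrile | O=CC[C@@](O)(C(C)C)CC#N | intermediate
5 | 1-bromobut-2-yne | CC#CCBr | starting material
6 | (3R,5R)-3,5-dihydroxy-6-methyl-3-(propan-2-yl)octa-6,7-dienenitrile | C=C=C(C)[C@H](O)C[C@@](O)(C(C)C)CC#N | intermediate
7 | ketimine: (2E,6R,8R)-4-imino-9-methyl-6-(propan-2-yl)undeca-2,9,10-triene-6,8-diol (as its magnesium salt, formed in the flask) | C=C=C(C)[C@H](O)C[C@@](O)(C(C)C)CC(=N)/C=C/C | intermediate
8 | (2E,6S,8R)-6,8-dihydroxy-9-methyl-6-(propan-2-yl)undeca-2,9,10-trien-4-one | C=C=C(C)[C@H](O)C[C@@](O)(C(C)C)CC(=O)/C=C/C | intermediate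
9 | triethyl{[(2E,4Z,6R,8R)-9-methyl-6-(propan-2-yl)-6,8-bis(triethylsilyloxy)undeca-2,4,9,10-tetraen-4-yl]oxy}silane | C=C=C(C)[C@H](O[Si](CC)(CC)CC)C[C@@](O[Si](CC)(CC)CC)(C(C)C)/C=C(O[Si](CC)(CC)CC)/C=C/C | intermediate
10 | triethyl({(1R,3R,3aS,6R,8aR)-6,8a-dimethyl-3-(propan-2-yl)-1,3-bis[(triethylsilyl)oxy]-1,2,3,3a,6,8a-hexahydroazulen-4-yl}oxy)silane (trans-fused; C1=C2 enol ether, C4=C5, C3 methyl β, C7 and C9 silyloxy β, isopropyl α, H10 α) | CC[Si](CC)(CC)OC1=C[C@H](C)C=C[C@@]2(C)[C@H](O[Si](CC)(CC)CC)C[C@@](O[Si](CC)(CC)CC)(C(C)C)[C@H]12 | intermediate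
11 | triethyl({(1R,3R,3aS,8aR)-6,8a-dimethyl-3-(propan-2-yl)-1,3-bis[(triethylsilyl)oxy]-1,2,3,3a,8,8a-hexahydroazulen-4-yl}oxy)silane (conjugated dienol ether C1=C2–C3=C4) | CC[Si](CC)(CC)OC1=CC(C)=CC[C@@]2(C)[C@H](O[Si](CC)(CC)CC)C[C@@](O[Si](CC)(CC)CC)(C(C)C)[C@H]12 | intermediate
12 | (1R,3R,3aR,8aR)-1,3-dihydroxy-6,8a-dimethyl-3-(propan-2-yl)-1,2,3,3a,8,8a-hexahydroazulen-4(5H)-one (C7 hydroxyl β) | O=C1CC(C)=CC[C@@]2(C)[C@H](O)C[C@@](O)(C(C)C)[C@H]12 | intermediate
13 | (3R,3aR,8aR)-3-hydroxy-6,8a-dimethyl-3-(propan-2-yl)-2,3,3a,5,8,8a-hexahydroazulene-1,4-dione | O=C1CC(C)=CC[C@@]2(C)C(=O)C[C@@](O)(C(C)C)[C@H]12 | intermediate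
14 | (1S,3R,3aS,4S,8aR)-6,8a-dimethyl-3-(propan-2-yl)-1,2,3,3a,4,5,8,8a-octahydroazulene-1,3,4-triol | O[C@H]1CC(C)=CC[C@@]2(C)[C@@H](O)C[C@@](O)(C(C)C)[C@H]12 | intermediate
15 | angelic acid, (2Z)-2-methylbut-2-enoic acid | C/C=C(/C)C(=O)O | starting material
16 | (1S,3R,3aS,4S,8aR)-3-hydroxy-6,8a-dimethyl-3-(propan-2-yl)-1,2,3,3a,4,5,8,8a-octahydroazulene-1,4-diyl bis[(2Z)-2-methylbut-2-enoate] | C/C=C(/C)C(=O)O[C@H]1CC(C)=CC[C@@]2(C)[C@@H](OC(=O)/C(C)=C\C)C[C@@](O)(C(C)C)[C@H]12 | target

Total step count: 11. Longest linear sequence: 11 steps (1 to 16).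

Steps most likely to fail

Step 6. The cascade may stop after the first C–C bond by protodeauration of the vinylgold intermediate, the tertiary allylic silyl ether may ionise, the gold carbene may contract the ring by alkyl shift, or facial control by C9 may be incomplete. The fallback sets out from 9 and returns at 10, making the two bonds in separate known reactions. The same gold complex in CH2Cl2 containing MeOH as proton source is used for a Conia-ene-type 5-exo carbocyclisation of the silyl enol ether onto the allene, which should give the vinylcyclopentyl enone F1. Conjugate addition of (CH2=CH)2CuLi with Et3SiCl trapping (THF, −78 °C) forms the C3–C4 bond and gives the silyl enol ether F2 as both C3 epimers. Ring-closing metathesis with second-generation Grubbs catalyst (CH2Cl2, 40 °C) between the C6 vinyl group and the new C3 vinyl group then closes the seven-membered ring at C4=C5 and gives 10 (both C3 epimers converge in step 7).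

Step 8. The dienolate may be protonated at the γ-carbon, the β,γ-enone may reconjugate under fluoride, or the alkene migration of step 7 may be incomplete. The fallback sets out from 10, bypasses step 7 as well, and returns at 12. Saegusa–Ito oxidation (Pd(OAc)2, MeCN) of the enol ether should give the linear 2,4-dienone F3. Lithium in liquid NH3/THF with t-BuOH (1 equiv) at −78 °C, quenched with solid NH4Cl, performs a 1,6-reduction to the dienolate with kinetic α-protonation and should give the β,γ-unsaturated ketone F4. HF·pyridine in THF removes the two silyl ethers to give 12.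

Step 11. Forced acylation of two hindered secondary hydroxyls may isomerise the angeloyl group to tigloyl or leave the second hydroxyl free. The fallback sets out from 14 and returns at 16 by building the Z-alkenes after acylation. Esterification with 2-[bis(2,2,2-trifluoroethoxy)phosphoryl]propanoic acid (DCC, DMAP, CH2Cl2) gives the bis(phosphonopropanoate) F5. Still–Gennari olefination with acetaldehyde (KN(SiMe3)2, 18-crown-6, THF, −78 °C) should then form both (Z)-2-methylbut-2-enoates and give 16.

Further compounds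
F1 | step 6 | (2E)-1-[2-ethenyl-2-methyl-5-(propan-2-yl)-3,5-bis(triethylsilyloxy)cyclopentyl]but-2-en-1-one (ring configuration as in 10) | C=C[C@@]1(C)[C@H](O[Si](CC)(CC)CC)C[C@@](O[Si](CC)(CC)CC)(C(C)C)[C@@H]1C(=O)/C=C/C
F2 | step 6 | triethyl({1-[2-ethenyl-2-methyl-5-(propan-2-yl)-3,5-bis(triethylsilyloxy)cyclopentyl]-3-methylpenta-1,4-dien-1-yl}oxy)silane (both C3 epimers) | C=C[C@@]1(C)[C@H](O[Si](CC)(CC)CC)C[C@@](O[Si](CC)(CC)CC)(C(C)C)[C@@H]1C(O[Si](CC)(CC)CC)=CC(C)C=C
F3 | step 8 | 6,8a-dimethyl-3-(propan-2-yl)-1,3-bis(triethylsilyloxy)-2,3,3a,8a-tetrahydroazulen-4(1H)-one (ring configuration as in 10; C2=C3 and C4=C5) | O=C1C=C(C)C=C[C@@]2(C)[C@H](O[Si](CC)(CC)CC)C[C@@](O[Si](CC)(CC)CC)(C(C)C)[C@H]12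
F4 | step 8 | bis(triethylsilyl) ether of 12 | O=C1CC(C)=CC[C@@]2(C)[C@H](O[Si](CC)(CC)CC)C[C@@](O[Si](CC)(CC)CC)(C(C)C)[C@H]12
F5 | step 11 | 1,4-bis{2-[bis(2,2,2-trifluoroethoxy)phosphoryl]propanoate} of 14 | CC(C(=O)O[C@H]1CC(C)=CC[C@@]2(C)[C@@H](OC(=O)C(C)P(=O)(OCC(F)(F)F)OCC(F)(F)F)C[C@@](O)(C(C)C)[C@H]12)P(=O)(OCC(F)(F)F)OCC(F)(F)F
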